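**Plan**

1. Retrosynthesis: the three free phenols of rings B and B' are first masked as benzyl ethers. Then, in each phloroglucinol ring (ring A carries the 2,4-dihydroxy-6-methylbenzoyl ring B, ring A' the 4-hydroxy-2-methoxy-6-methylbenzoyl ring B'), the bond between the aroyl-bearing carbon and the hydroxyl-bearing carbon next to the bridge is cut.
2. Enabling feature: round ring A or A' the atoms read C(bridge CH2)–C(OMe)–CH–C(OH)–C(aroyl)–C(OH). This is C3–C4–C5–C6–(exocyclic CH2)–C2 of a 3-alkyl-4-methoxy-6-(aroylmethyl)-2-pyrone, so both rings unfold into one methylene-bridged bis-pyrone 14 that already holds the diarylmethane CH2 and both ring methyl ethers.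
3. Further cuts: the two CH2–C(O)Ar bonds of 14 (lateral lithiation of the pyrone 6-methyl groups, addition to two differently protected orsellinaldehydes, one double oxidation) and the two pyrone C3–CH2 bonds (formaldehyde).
4. Forward: two bought pyrone rings are joined at C3 and O-methylated; the arms carrying the intact rings B and B' are attached one after the other; rings A and A' then form together in step 9; hydrogenolysis ends the route.
5. Stereochemistry: the target has no stereocentre. The carbinol centres of 11 and 13 are racemic and are removed in step 8; the cis arrangement of ester and keto chain needed for ring closure is fixed by the pyrone rings.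

Key step: step 9

Remark: 2,4-dihydroxy-6-methylbenzaldehyde (6) is taken as a catalogue compound (otherwise one Vilsmeier formylation from orcinol); aldehydes are used in place of orsellinate esters because a di-ortho-substituted benzoate is a poor acylating agent for the pyrone anion.

**Route**

Step 1
Reactants: 1 4-hydroxy-6-methyl-2H-pyran-2-one (2 equiv); 2 formaldehyde
Product: 4 3,3'-methylenebis(4-hydroxy-6-methyl-2H-pyran-2-one), via methylidene dione 3 (not isolated)
Conditions: 37% aq. CH2O (0.5 equiv), EtOH, 80 °C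
Reagents that add atoms: none
Why: The enolic C3 of the 4-hydroxy-2-pyrone condenses with formaldehyde (Knoevenagel) to the methylidene dione 3, which a second pyrone traps at once by Michael addition, the same domino course that turns 4-hydroxycoumarin into dicoumarol.

Step 2
Reactants: 4 3,3'-methylenebis(4-hydroxy-6-methyl-2H-pyran-2-one)
Product: 5 3,3'-methylenebis(4-methoxy-6-methyl-2H-pyran-2-one)
Conditions: Me2SO4 (2.5 equiv), K2CO3, acetone, reflux
Reagents that add atoms: dimethyl sulfate, COS(=O)(=O)OC
Why: Williamson-type O-methylation of the vinylogous acid with a hard electrophile under K2CO3 is the standard entry to 4-methoxy-2-pyrones and should favour O4 over C3 and over the 2-methoxy-4-pyrone isomer.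

Step 3
Reactants: 6 2,4-dihydroxy-6-methylbenzaldehyde
Product: 7 2,4-bis(benzyloxy)-6-methylbenzaldehyde
Conditions: BnBr (2.5 equiv), K2CO3, DMF, 60 °C
Reagents that add atoms: benzyl bromide, BrCc1ccccc1
Why: Williamson ether synthesis with excess halide in DMF should alkylate both phenols, including the hydrogen-bonded 2-OH, while the non-enolisable aldehyde is untouched.

Step 4
Reactants: 6 2,4-dihydroxy-6-methylbenzaldehyde
Product: 8 4-(benzyloxy)-2-hydroxy-6-methylbenzaldehyde
Conditions: BnBr (1.05 equiv), NaHCO3, KI (cat.), MeCN, 80 °C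
Reagents that add atoms: benzyl bromide, BrCc1ccccc1
Why: Regioselective Williamson etherification, since the weak base ionises only the more acidic 4-OH para to the formyl group while the 2-OH stays locked in its hydrogen bond to the carbonyl.

Step 5
Reactants: 8 4-(benzyloxy)-2-hydroxy-6-methylbenzaldehyde
Product: 9 4-(benzyloxy)-2-methoxy-6-methylbenzaldehyde
Conditions: MeI, K2CO3, DMF, 40 °C
Reagents that add atoms: iodomethane, CI
Why: Williamson methylation of the remaining chelated phenol under the stronger base in DMF is routine for 2-hydroxybenzaldehydes.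

Step 6
Reactants: 5 3,3'-methylenebis(4-methoxy-6-methyl-2H-pyran-2-one) (2.5 equiv, excess recovered); 7 2,4-bis(benzyloxy)-6-methylbenzaldehyde
Product: 11 racemic mono-carbinol, 6-{2-[2,4-bis(benzyloxy)-6-methylphenyl]-2-hydroxyethyl}-4-methoxy-3-[(4-methoxy-6-methyl-2-oxo-2H-pyran-3-yl)methyl]-2H-pyran-2-one, via lithiomethyl pyrone 10 (not isolated)
Conditions: LiN(iPr)2 (1.0 equiv), THF, −78 °C; then 7 (0.9 equiv), −78 °C; aq. NH4Cl
Reagents that add atoms: none
Why: LiN(iPr)2 removes a proton from one 6-methyl group (lateral, vinylogous deprotonation of the 4-methoxy-2-pyrone) and the extended enolate 10 adds through its exocyclic carbon to the non-enolisable aldehyde in a vinylogous aldol addition, the excess of cheap 5 over base confining the reaction to one arm and the new carbinol centre being racemic and erased in step 8.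

Step 7
Reactants: 11 racemic mono-carbinol; 9 4-(benzyloxy)-2-methoxy-6-methylbenzaldehyde
Product: 13 diol (mixture of the two racemic diastereomers), 11 in which the second pyrone 6-methyl has become CH2–CH(OH)–[4-(benzyloxy)-2-methoxy-6-methylphenyl], via dilithio species 12 (not isolated)
Conditions: LiN(iPr)2 (2.2 equiv), THF, −78 °C; then 9 (1.3 equiv), −78 °C; aq. NH4Cl
Reagents that add atoms: none
Why: The first equivalent of base turns the hydroxyl into its lithium alkoxide, the second deprotonates the remaining 6-methyl group, and the carbanion of 12 adds to 9 in a second vinylogous aldol addition, the uncontrolled configuration of the two carbinol centres being immaterial because both are oxidised next.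

Step 8
Reactants: 13 diol
Product: 14 bis-ketone, methylene-bridged bis(4-methoxy-2-pyrone) carrying 6-[2-(2,4-bis(benzyloxy)-6-methylphenyl)-2-oxoethyl] on one ring and 6-[2-(4-(benzyloxy)-2-methoxy-6-methylphenyl)-2-oxoethyl] on the other
Conditions: IBX (2-iodoxybenzoic acid, 3 equiv), DMSO, 25 °C
Reagents that add atoms: none
Why: IBX oxidation of both secondary benzylic alcohols to aryl ketones runs under neutral conditions, which should spare the electron-rich benzylic carbinols from ionisation or dehydration to styrylpyrones and removes both stereocentres.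

Step 9
Reactants: 14 bis-ketone
Product: 16 tri-O-benzyl ether of the target (ring B 2,4-di-O-benzyl, ring B' 4-O-benzyl), via ring-opened bis(diketo enoate) 15 (not isolated)
Conditions: Mg(OMe)2 (10 equiv), MeOH, reflux; then 1 M HCl, 0 °C
Reagents that add atoms: none
Why: Methoxide adds to each lactone carbonyl (pyrone C2) and the ring opens to a methyl ester whose enol ether double bond keeps the ester carbon and the new 5,7-diketone chain cis, as they were in the pyrone; magnesium then holds the diketone as its chelated enolate, and its central carbon (the former exocyclic CH2 of the aroylmethyl arm) attacks the ester carbon, expels methoxide, and the cyclohexadienone enolises to the phenol. The closest known reaction is the base-mediated refolding of 4-methoxy-6-(2-oxoalkyl)-2-pyrones into 2-acyl-5-methoxyresorcinols, an intramolecular Claisen condensation, which here runs once on each half of the molecule. Rings A and A' each close by a 6-exo-trig (enolendo) attack of the diketone carbon on the exocyclic ester carbonyl, forming the C(aroyl)–C(OH) bond. No stereocentre is created. The step needs C-acylation by the central diketone carbon in preference to aldol closure onto the aryl ketone, retro-Claisen loss of the aroyl group and O-cyclisation to a 4-pyranone: pyrone C3 carries the bridge and no hydrogen, so it cannot act as an aldol donor, the di-ortho-substituted aroyl carbonyl is shielded from methoxide, and magnesium chelation keeps the diketone a carbon nucleophile next to the ester. The 4-methoxy groups pass unchanged into the aryl methyl ethers and the bridging CH2 is not touched.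

Step 10
Reactants: 16 tri-O-benzyl ether of the target
Product: 17 target, bis(3-aroyl-2,4-dihydroxy-6-methoxyphenyl)methane with 2,4-dihydroxy-6-methylbenzoyl on ring A and 4-hydroxy-2-methoxy-6-methylbenzoyl on ring A'
Conditions: H2 (1 atm), 10% Pd/C, EtOAc/MeOH, 25 °C
Reagents that add atoms: none
Why: Palladium-catalysed hydrogenolysis should cleave the three aryl benzyl ethers while the hydrogen-bonded, di-ortho-substituted benzophenone carbonyls and the diarylmethane bridge resist reduction at atmospheric pressure.

**Compound list**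

1 | 4-hydroxy-6-methyl-2H-pyran-2-one | CC1=CC(O)=CC(=O)O1 | starting material
2 | formaldehyde (37% aqueous) | C=O | starting material
3 | 6-methyl-3-methylidene-2H-pyran-2,4(3H)-dione | CC1=CC(=O)C(=C)C(=O)O1 | intermediate
4 | 3,3'-methylenebis(4-hydroxy-6-methyl-2H-pyran-2-one) | CC1=CC(O)=C(CC2=C(O)C=C(C)OC2=O)C(=O)O1 | intermediate
5 | 3,3'-methylenebis(4-methoxy-6-methyl-2H-pyran-2-one) | COC1=C(CC2=C(OC)C=C(C)OC2=O)C(=O)OC(C)=C1 | intermediate
6 | 2,4-dihydroxy-6-methylbenzaldehyde (orsellinaldehyde) | Cc1cc(O)cc(O)c1C=O | starting material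
7 | 2,4-bis(benzyloxy)-6-methylbenzaldehyde | Cc1cc(OCc2ccccc2)cc(OCc2ccccc2)c1C=O | intermediate
8 | 4-(benzyloxy)-2-hydroxy-6-methylbenzaldehyde | Cc1cc(OCc2ccccc2)cc(O)c1C=O | intermediate
9 | 4-(benzyloxy)-2-methoxy-6-methylbenzaldehyde | COc1cc(OCc2ccccc2)cc(C)c1C=O | intermediate
10 | mono-lithiated 5 (6-lithiomethyl on one pyrone ring) | [Li]CC1=CC(OC)=C(CC2=C(OC)C=C(C)OC2=O)C(=O)O1 | intermediate
11 | racemic 6-{2-[2,4-bis(benzyloxy)-6-methylphenyl]-2-hydroxyethyl}-4-methoxy-3-[(4-methoxy-6-methyl-2-oxo-2H-pyran-3-yl)methyl]-2H-pyran-2-one | COC1=C(CC2=C(OC)C=C(C)OC2=O)C(=O)OC(CC(O)c2c(C)cc(OCc3ccccc3)cc2OCc2ccccc2)=C1 | intermediate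
12 | dilithio derivative of 11 (lithium alkoxide, lithiomethyl on the other pyrone) | [Li]CC1=CC(OC)=C(CC2=C(OC)C=C(CC(O[Li])c3c(C)cc(OCc4ccccc4)cc3OCc3ccccc3)OC2=O)C(=O)O1 | intermediate
13 | 6-{2-[2,4-bis(benzyloxy)-6-methylphenyl]-2-hydroxyethyl}-3-[(6-{2-[4-(benzyloxy)-2-methoxy-6-methylphenyl]-2-hydroxyethyl}-4-methoxy-2-oxo-2H-pyran-3-yl)methyl]-4-methoxy-2H-pyran-2-one (both carbinol centres unassigned, diastereomer mixture) | COC1=C(CC2=C(OC)C=C(CC(O)c3c(C)cc(OCc4ccccc4)cc3OC)OC2=O)C(=O)OC(CC(O)c2c(C)cc(OCc3ccccc3)cc2OCc2ccccc2)=C1 | intermediate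
14 | 6-{2-[2,4-bis(benzyloxy)-6-methylphenyl]-2-oxoethyl}-3-[(6-{2-[4-(benzyloxy)-2-methoxy-6-methylphenyl]-2-oxoethyl}-4-methoxy-2-oxo-2H-pyran-3-yl)methyl]-4-methoxy-2H-pyran-2-one | COC1=C(CC2=C(OC)C=C(CC(=O)c3c(C)cc(OCc4ccccc4)cc3OC)OC2=O)C(=O)OC(CC(=O)c2c(C)cc(OCc3ccccc3)cc2OCc2ccccc2)=C1 | intermediate
15 | ring-opened (2E,2'E) bis(methyl 3-methoxy-5,7-dioxo-7-arylhept-2-enoate) joined through CH2 at C2 and C2', drawn in the neutral keto form (magnesium chelate in the flask) | COC(=O)/C(C\C(C(=O)OC)=C(/OC)CC(=O)CC(=O)c1c(C)cc(OCc2ccccc2)cc1OC)=C(/OC)CC(=O)CC(=O)c1c(C)cc(OCc2ccccc2)cc1OCc1ccccc1 | intermediate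
16 | tri-O-benzyl ether of the target (ring B 2,4-di-O-benzyl, ring B' 4-O-benzyl) | COc1cc(O)c(C(=O)c2c(C)cc(OCc3ccccc3)cc2OCc2ccccc2)c(O)c1Cc1c(OC)cc(O)c(C(=O)c2c(C)cc(OCc3ccccc3)cc2OC)c1O | intermediate
17 | CNP0596095.0, bis(3-aroyl-2,4-dihydroxy-6-methoxyphenyl)methane with 2,4-dihydroxy-6-methylbenzoyl (ring A) and 4-hydroxy-2-methoxy-6-methylbenzoyl (ring A') | COc1cc(O)c(C(=O)c2c(C)cc(O)cc2O)c(O)c1Cc1c(OC)cc(O)c(C(=O)c2c(C)cc(O)cc2OC)c1O | target

**Count**

Total steps: 10. Longest linear sequence: 7 steps (steps 1, 2, 6, 7, 8, 9, 10, from 1 to 17).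

**Steps most likely to fail**

Step 9. The risk is incomplete double refolding. Once one ring has closed, the half-product carries magnesium phenoxides next to the second lactone, so methoxide addition there may stall while prolonged heating brings on retro-Claisen loss of an aroyl group. The fallback closes the rings one at a time; it sets out from 11 and comes back to the route at 17.
- IBX oxidation of 11 should give the mono-ketone F1.
- Mg(OMe)2 in methanol refolds its one armed pyrone to the half-refolded benzophenone F2; the unarmed 4-methoxy-6-methylpyrone ring is expected to survive.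
- Benzylation of the two new phenols (BnBr, K2CO3, DMF) gives the tetrabenzyl ether F3, which removes the phenoxide charges.
- Lateral lithiation with LiN(iPr)2 and addition to 9 gives the carbinol F4, and IBX the ketone F5.
- A second Mg(OMe)2 treatment gives the pentabenzyl ether F6, and hydrogenolysis (H2, Pd/C) of all five benzyl ethers gives 17.

Step 6. The risk is loss of control over how many of the two equivalent methyl groups are lithiated, leading to double addition of 7, made worse if 5 is poorly soluble at −78 °C. The fallback moves the differentiation to the formaldehyde condensation; it sets out from 1 (with 7) and comes back at 11.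
- The dianion of 1 (LiN(iPr)2, 2.2 equiv, THF, −78 °C) is added to 7 to give the hydroxypyrone carbinol F7.
- F7 is condensed with aqueous formaldehyde in the presence of a large excess of 1, so that F7 should end up almost entirely in the crossed dipyranylmethane F8; the surplus 1 becomes 4, which the route uses anyway.
- O-Methylation of both enols of F8 with Me2SO4/K2CO3, which leaves the secondary alcohol alone, gives 11.

Step 7. The risk is retro-aldol cleavage of the lithium alkoxide under excess base, which would scramble the aryl groups between the arms, or deprotonation on the already substituted arm. The fallback avoids the alkoxide; it sets out from 11 and comes back at 13.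
- Silylation of 11 (Et3SiCl, imidazole, DMF) gives the triethylsilyl ether F9.
- One equivalent of LiN(iPr)2 and addition to 9 gives the mono-silylated diol F10.
- Desilylation with Bu4NF/AcOH in THF gives 13.

**Further compounds**

F1 | step 9 | 6-{2-[2,4-bis(benzyloxy)-6-methylphenyl]-2-oxoethyl}-4-methoxy-3-[(4-methoxy-6-methyl-2-oxo-2H-pyran-3-yl)methyl]-2H-pyran-2-one | COC1=C(CC2=C(OC)C=C(C)OC2=O)C(=O)OC(CC(=O)c2c(C)cc(OCc3ccccc3)cc2OCc2ccccc2)=C1
F2 | step 9 | [2,4-bis(benzyloxy)-6-methylphenyl]{2,6-dihydroxy-4-methoxy-3-[(4-methoxy-6-methyl-2-oxo-2H-pyran-3-yl)methyl]phenyl}methanone | COc1cc(O)c(C(=O)c2c(C)cc(OCc3ccccc3)cc2OCc2ccccc2)c(O)c1CC1=C(OC)C=C(C)OC1=O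
F3 | step 9 | di-O-benzyl ether of F2 (tetrabenzyl ether) | COc1cc(OCc2ccccc2)c(C(=O)c2c(C)cc(OCc3ccccc3)cc2OCc2ccccc2)c(OCc2ccccc2)c1CC1=C(OC)C=C(C)OC1=O
F4 | step 9 | racemic carbinol from F3 and 9, pyrone 6-substituent CH2–CH(OH)–[4-(benzyloxy)-2-methoxy-6-methylphenyl] | COc1cc(OCc2ccccc2)c(C(=O)c2c(C)cc(OCc3ccccc3)cc2OCc2ccccc2)c(OCc2ccccc2)c1CC1=C(OC)C=C(CC(O)c2c(C)cc(OCc3ccccc3)cc2OC)OC1=O
F5 | step 9 | ketone from F4, pyrone 6-substituent CH2–C(=O)–[4-(benzyloxy)-2-methoxy-6-methylphenyl] | COc1cc(OCc2ccccc2)c(C(=O)c2c(C)cc(OCc3ccccc3)cc2OCc2ccccc2)c(OCc2ccccc2)c1CC1=C(OC)C=C(CC(=O)c2c(C)cc(OCc3ccccc3)cc2OC)OC1=O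
F6 | step 9 | penta-O-benzyl ether of the target (ring A 2,4-di-O-benzyl, ring B 2,4-di-O-benzyl, ring B' 4-O-benzyl) | COc1cc(OCc2ccccc2)c(C(=O)c2c(C)cc(OCc3ccccc3)cc2OCc2ccccc2)c(OCc2ccccc2)c1Cc1c(OC)cc(O)c(C(=O)c2c(C)cc(OCc3ccccc3)cc2OC)c1O
F7 | step 6 | racemic 6-{2-[2,4-bis(benzyloxy)-6-methylphenyl]-2-hydroxyethyl}-4-hydroxy-2H-pyran-2-one | OC1=CC(=O)OC(CC(O)c2c(C)cc(OCc3ccccc3)cc2OCc2ccccc2)=C1
F8 | step 6 | racemic 6-{2-[2,4-bis(benzyloxy)-6-methylphenyl]-2-hydroxyethyl}-4-hydroxy-3-[(4-hydroxy-6-methyl-2-oxo-2H-pyran-3-yl)methyl]-2H-pyran-2-one | OC1=C(CC2=C(O)C=C(C)OC2=O)C(=O)OC(CC(O)c2c(C)cc(OCc3ccccc3)cc2OCc2ccccc2)=C1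
F9 | step 7 | triethylsilyl ether of 11 | COC1=C(CC2=C(OC)C=C(C)OC2=O)C(=O)OC(CC(O[Si](CC)(CC)CC)c2c(C)cc(OCc3ccccc3)cc2OCc2ccccc2)=C1
F10 | step 7 | mono-triethylsilyl ether of 13 (silyl on the carbinol of the bis(benzyloxy)aryl arm) | COC1=C(CC2=C(OC)C=C(CC(O)c3c(C)cc(OCc4ccccc4)cc3OC)OC2=O)C(=O)OC(CC(O[Si](CC)(CC)CC)c2c(C)cc(OCc3ccccc3)cc2OCc2ccccc2)=C1
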